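**Strategy.** The C2–aryl bond is made last: a (3S)-chroman-2-ol is joined with 2,4-diformylphloroglucinol by Friedel–Crafts arylation at C2, anti to the C3 isopropyl group. The dihydropyran ring (O1, C2, C3, C4, C4a, C8a) comes from a 2,3-dihydrobenzofuran: in an NHC-catalysed redox ring expansion the aryl oxygen O1 leaves the quaternary carbon that becomes C3 and re-closes on the former formyl carbon (C2) as a six-membered lactone, while a chiral carbene sets C3 by face-selective protonation. The step exploits the O1–C2–C3 array, in which C3 carries hydrogen beside oxidised C2, and the acyl-stabilised phenoxide O1 of ring A. The precursor is a racemic 2-formyl-2-isopropyl-dihydrobenzofuran.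

Key step: step 7

Remark (assumption): the sense of induction of the chiral triazolium catalyst in step 7 cannot be predicted with certainty; the antipode that delivers (3S)-11 is to be fixed after the first run, both antipodes being catalogue compounds.

Step 1
Reactants: 1 prop-2-yn-1-ol; 2 isopropylmagnesium chloride
Product: 3 3-methyl-2-methylidenebutan-1-ol
Conditions: i-PrMgCl (2.5 equiv), CuI (10 mol%), THF/Et2O, 0 °C to rt; aq. NH4Cl
Reagents that add atoms: none
Why: Copper-catalysed carbomagnesiation of the magnesium propargyl alkoxide places the alkyl group on the internal alkyne carbon (alkoxide-directed), and hydrolysis should give the 2-substituted allylic alcohol.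

Step 2
Reactants: 4 1-(2,4,6-trihydroxyphenyl)-3-methylbutan-1-one; 3 3-methyl-2-methylidenebutan-1-ol
Product: 5 1-{2,6-dihydroxy-4-[(3-methyl-2-methylidenebutyl)oxy]phenyl}-3-methylbutan-1-one
Conditions: PPh3, DIAD, THF, 0 °C to rt
Reagents that add atoms: none
Why: Mitsunobu etherification; the 4-OH (para to the ketone) is the most acidic phenol and the only one outside the carbonyl chelate, so mono-O-alkylation is expected there.

Step 3
Reactants: 5 1-{2,6-dihydroxy-4-[(3-methyl-2-methylidenebutyl)oxy]phenyl}-3-methylbutan-1-one
Product: 6 1-{2,6-bis(methoxymethoxy)-4-[(3-methyl-2-methylidenebutyl)oxy]phenyl}-3-methylbutan-1-one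
Conditions: NaH (2.4 equiv), MOMCl (2.4 equiv), DMF, 0 °C to rt
Reagents that add atoms: chloromethyl methyl ether COCCl
Why: Williamson-type acetal protection of the two chelated phenoxides; the MOM ethers block O-5 and O-7 of the later chroman, so that only one oxygen can become the ring oxygen.

Step 4
Reactants: 6 1-{2,6-bis(methoxymethoxy)-4-[(3-methyl-2-methylidenebutyl)oxy]phenyl}-3-methylbutan-1-one
Product: 7 1-[4-hydroxy-2,6-bis(methoxymethoxy)-3-(3-methyl-2-methylidenebutyl)phenyl]-3-methylbutan-1-one
Conditions: N,N-diethylaniline, 185 °C, sealed tube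
Reagents that add atoms: none
Why: Aromatic Claisen rearrangement ([3,3]) onto one of the two equivalent free ortho carbons; rearomatisation frees the 4-OH as the only unprotected phenol, which fixes the future O1 para to the acyl group.

Step 5
Reactants: 7 1-[4-hydroxy-2,6-bis(methoxymethoxy)-3-(3-methyl-2-methylidenebutyl)phenyl]-3-methylbutan-1-one
Product: 9 rac-1-[2-(hydroxymethyl)-4,6-bis(methoxymethoxy)-2-(propan-2-yl)-2,3-dihydro-1-benzofuran-5-yl]-3-methylbutan-1-one, via epoxide 8 (not isolated)
Conditions: m-CPBA (1.1 equiv), NaHCO3, CH2Cl2, 0 °C; then CSA (5 mol%), rt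
Reagents that add atoms: 3-chloroperoxybenzoic acid O=C(OO)c1cccc(Cl)c1
Why: Prilezhaev epoxidation of the 1,1-disubstituted alkene, then acid-promoted 5-exo-tet opening by the single free phenol at the tertiary epoxide carbon (Markovnikov and Baldwin-favoured) should close the dihydrobenzofuran; the quaternary centre is racemic and is erased in step 7.

Step 6
Reactants: 9 rac-1-[2-(hydroxymethyl)-4,6-bis(methoxymethoxy)-2-(propan-2-yl)-2,3-dihydro-1-benzofuran-5-yl]-3-methylbutan-1-one
Product: 10 rac-4,6-bis(methoxymethoxy)-5-(3-methylbutanoyl)-2-(propan-2-yl)-2,3-dihydro-1-benzofuran-2-carbaldehyde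
Conditions: Dess–Martin periodinane, NaHCO3, CH2Cl2, rt
Reagents that add atoms: none
Why: Dess–Martin oxidation of the neopentyl-type primary alcohol; the α-aryloxy aldehyde has no α-hydrogen and cannot enolise.

Step 7
Reactants: 10 rac-4,6-bis(methoxymethoxy)-5-(3-methylbutanoyl)-2-(propan-2-yl)-2,3-dihydro-1-benzofuran-2-carbaldehyde
Product: 11 (3S)-5,7-bis(methoxymethoxy)-6-(3-methylbutanoyl)-3-(propan-2-yl)-3,4-dihydro-2H-chromen-2-one
Conditions: aminoindanol-derived N-C6F5 triazolium tetrafluoroborate (10 mol%), i-Pr2NEt (10 mol%), toluene, 4 Å MS, 0 °C to rt; AcOH quench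
Reagents that add atoms: none
Why: Proposed new method: the carbene adds to the non-enolisable aldehyde to give the Breslow intermediate, whose enaminol expels the aryloxide O1 from the adjacent quaternary carbon (E1cB-like; the para-acyl phenoxide of ring A is a good nucleofuge and the only leaving group available), so the five-membered ring opens to an azolium enol bearing isopropyl and CH2Ar at the future C3; C-protonation inside the chiral pocket of the triazolium then creates C3 and an acyl azolium, which the tethered phenoxide O1 closes by 6-exo-trig acyl substitution with release of the carbene. The closest known reactions are the achiral NHC-catalysed ring expansion of oxacycloalkane-2-carbaldehydes to lactones and the NHC-catalysed enantioselective protonation of azolium enols from α-heteroatom-substituted aldehydes; their combination on an α,α-dialkyl enol is the new element. The C3 stereocentre is controlled by the catalyst alone, because the substrate stereocentre is erased in the enol. The step needs clean lactonisation and no later epimerisation of the α-acidic aryl lactone, which the catalytic amount of weak base, the low temperature and the acidic quench are meant to secure.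

Step 8
Reactants: 11 (3S)-5,7-bis(methoxymethoxy)-6-(3-methylbutanoyl)-3-(propan-2-yl)-3,4-dihydro-2H-chromen-2-one
Product: 12 1-[(3S)-2-hydroxy-5,7-bis(methoxymethoxy)-3-(propan-2-yl)-3,4-dihydro-2H-chromen-6-yl]-3-methylbutan-1-one (anomer mixture)
Conditions: DIBAL-H (1.1 equiv), toluene, −78 °C; Rochelle salt
Reagents that add atoms: none
Why: Partial hydride reduction of the activated aryl lactone to the lactol through the aluminate that is stable at −78 °C; the di-ortho-substituted, twisted aryl ketone should react much more slowly, and C3 is not touched.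

Step 9
Reactants: 12 1-[(3S)-2-hydroxy-5,7-bis(methoxymethoxy)-3-(propan-2-yl)-3,4-dihydro-2H-chromen-6-yl]-3-methylbutan-1-one; 13 2,4,6-trihydroxybenzene-1,3-dicarbaldehyde
Product: 15 5-[(2R,3S)-5,7-dihydroxy-6-(3-methylbutanoyl)-3-(propan-2-yl)-3,4-dihydro-2H-chromen-2-yl]-2,4,6-trihydroxybenzene-1,3-dicarbaldehyde (CNP0551232.1), via MOM ether 14 (not isolated)
Conditions: 13 (2 equiv), Sc(OTf)3 (10 mol%), MeCN/CH2Cl2, 0 °C to rt; then 3 M HCl in MeOH, 0 °C to rt
Reagents that add atoms: none
Why: Lewis-acid ionisation of the lactol gives the 3-substituted chroman-2-ylium ion, which the single free ring carbon of 13 attacks (Friedel–Crafts C-arylation, possibly through the O-aryl acetal and a Fries-type O-to-C shift) on the face anti to the C3 isopropyl group, so the 2,3-trans (2R) isomer, which should also be the more stable one, is expected; acidic methanolysis then removes both MOM groups.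

**Compound list**

1 | prop-2-yn-1-ol | C#CCO | starting material
2 | isopropylmagnesium chloride | CC(C)[Mg]Cl | starting material
3 | 3-methyl-2-methylidenebutan-1-ol | C=C(CO)C(C)C | intermediate
4 | 1-(2,4,6-trihydroxyphenyl)-3-methylbutan-1-one | CC(C)CC(=O)c1c(O)cc(O)cc1O | starting material
5 | 1-{2,6-dihydroxy-4-[(3-methyl-2-methylidenebutyl)oxy]phenyl}-3-methylbutan-1-one | CC(C)CC(=O)c1c(O)cc(OCC(=C)C(C)C)cc1O | intermediate
6 | 1-{2,6-bis(methoxymethoxy)-4-[(3-methyl-2-methylidenebutyl)oxy]phenyl}-3-methylbutan-1-one | CC(C)CC(=O)c1c(OCOC)cc(OCC(=C)C(C)C)cc1OCOC | intermediate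
7 | 1-[4-hydroxy-2,6-bis(methoxymethoxy)-3-(3-methyl-2-methylidenebutyl)phenyl]-3-methylbutan-1-one | CC(C)CC(=O)c1c(OCOC)cc(O)c(CC(=C)C(C)C)c1OCOC | intermediate
8 | rac-1-(4-hydroxy-2,6-bis(methoxymethoxy)-3-{[2-(propan-2-yl)oxiran-2-yl]methyl}phenyl)-3-methylbutan-1-one | CC(C)CC(=O)c1c(OCOC)cc(O)c(CC2(CO2)C(C)C)c1OCOC | intermediate
9 | rac-1-[2-(hydroxymethyl)-4,6-bis(methoxymethoxy)-2-(propan-2-yl)-2,3-dihydro-1-benzofuran-5-yl]-3-methylbutan-1-one | CC(C)CC(=O)c1c(OCOC)cc2c(c1OCOC)CC(CO)(C(C)C)O2 | intermediate
10 | rac-4,6-bis(methoxymethoxy)-5-(3-methylbutanoyl)-2-(propan-2-yl)-2,3-dihydro-1-benzofuran-2-carbaldehyde | CC(C)CC(=O)c1c(OCOC)cc2c(c1OCOC)CC(C=O)(C(C)C)O2 | intermediate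
11 | (3S)-5,7-bis(methoxymethoxy)-6-(3-methylbutanoyl)-3-(propan-2-yl)-3,4-dihydro-2H-chromen-2-one | CC(C)CC(=O)c1c(OCOC)cc2c(c1OCOC)C[C@@H](C(C)C)C(=O)O2 | intermediate
12 | 1-[(3S)-2-hydroxy-5,7-bis(methoxymethoxy)-3-(propan-2-yl)-3,4-dihydro-2H-chromen-6-yl]-3-methylbutan-1-one | CC(C)CC(=O)c1c(OCOC)cc2c(c1OCOC)C[C@@H](C(C)C)C(O)O2 | intermediate
13 | 2,4,6-trihydroxybenzene-1,3-dicarbaldehyde | O=Cc1c(O)cc(O)c(C=O)c1O | starting material
14 | 5-[(2R,3S)-5,7-bis(methoxymethoxy)-6-(3-methylbutanoyl)-3-(propan-2-yl)-3,4-dihydro-2H-chromen-2-yl]-2,4,6-trihydroxybenzene-1,3-dicarbaldehyde | CC(C)CC(=O)c1c(OCOC)cc2c(c1OCOC)C[C@@H](C(C)C)[C@H](c1c(O)c(C=O)c(O)c(C=O)c1O)O2 | intermediate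
15 | 5-[(2R,3S)-5,7-dihydroxy-6-(3-methylbutanoyl)-3-(propan-2-yl)-3,4-dihydro-2H-chromen-2-yl]-2,4,6-trihydroxybenzene-1,3-dicarbaldehyde | CC(C)CC(=O)c1c(O)cc2c(c1O)C[C@@H](C(C)C)[C@H](c1c(O)c(C=O)c(O)c(C=O)c1O)O2 | target

Total step count: 9. Longest linear sequence: 9 steps (1 to 15 through steps 1–9; 4 and 13 enter as single building blocks).

**Steps most likely to fail**

Step 7 (proposed new method). The process at risk is the facial selectivity of the protonation of an azolium enol whose two carbon substituents (isopropyl, arylmethyl) differ only moderately, together with loss of enantiomeric purity by base-mediated enolisation of the aryl lactone once formed. The fallback sets out from 10: the ring expansion is run under the established achiral conditions for this reaction type (IMes·HCl, DBU, CH2Cl2, rt), which should give the racemic lactone rac-5,7-bis(methoxymethoxy)-6-(3-methylbutanoyl)-3-(propan-2-yl)-3,4-dihydro-2H-chromen-2-one F1. F1 is resolved by preparative chromatography on a chiral stationary phase (SFC), and the unwanted (3R) antipode is racemised with catalytic DBU and recycled. The (3S) antipode is compound 11, where the route is rejoined.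

Step 9. The process at risk is slow C-arylation by the doubly formylated, deactivated phenol 13. Slow trapping would allow loss of H-3 from the oxocarbenium ion (racemisation of C3 through the 4H-chromene), self-condensation at the free C8 of ring A, and, after MOM loss, acid-induced opening of the C2–O1 bond with reclosure on O-5. The fallback sets out from 12: acetylation (Ac2O, pyridine, DMAP) gives the anomeric acetate (3S)-5,7-bis(methoxymethoxy)-6-(3-methylbutanoyl)-3-(propan-2-yl)-3,4-dihydro-2H-chromen-2-yl acetate F2. F2 is coupled with 13 in two stages under BF3·OEt2 (CH2Cl2/MeCN, −78 to −20 °C): O-aryl acetal formation at low temperature, then Fries-type O-to-C rearrangement on warming, as in C-aryl glycoside synthesis. This should give 14 as an isolated compound, where the route is rejoined; the MOM groups are then removed separately with HCl in MeOH.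

Step 8. The process at risk is over-reduction: hydride delivery to the aryl ketone (possibly assisted by chelation through a MOM oxygen) or further reduction of the lactol. The fallback sets out from 11: both carbonyl groups are reduced on purpose with excess DIBAL-H (3 equiv, −78 to −40 °C) to the carbinol lactol (3S)-6-(1-hydroxy-3-methylbutyl)-5,7-bis(methoxymethoxy)-3-(propan-2-yl)-3,4-dihydro-2H-chromen-2-ol F3. Only the benzylic alcohol is then re-oxidised with activated MnO2 (CH2Cl2, rt), which should leave the lactol untouched and return the route to 12.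

**Further compounds**

F1 | step 7 | rac-5,7-bis(methoxymethoxy)-6-(3-methylbutanoyl)-3-(propan-2-yl)-3,4-dihydro-2H-chromen-2-one | CC(C)CC(=O)c1c(OCOC)cc2c(c1OCOC)CC(C(C)C)C(=O)O2
F2 | step 9 | (3S)-5,7-bis(methoxymethoxy)-6-(3-methylbutanoyl)-3-(propan-2-yl)-3,4-dihydro-2H-chromen-2-yl acetate | CC(C)CC(=O)c1c(OCOC)cc2c(c1OCOC)C[C@@H](C(C)C)C(OC(C)=O)O2
F3 | step 8 | (3S)-6-(1-hydroxy-3-methylbutyl)-5,7-bis(methoxymethoxy)-3-(propan-2-yl)-3,4-dihydro-2H-chromen-2-ol | CC(C)CC(O)c1c(OCOC)cc2c(c1OCOC)C[C@@H](C(C)C)C(O)O2
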